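Begin with the small charge of catalyst: at 2 mol% on substrate, each catalyst has to turn 50.0 times to carry the substrate charge through the cycle.

    substrate + free catalyst ⇌ catalyst intermediate A (K1 = 9.9 L mol⁻¹, k1 = 1.0 L mol⁻¹ min⁻¹)
    partner + catalyst intermediate A ⇌ catalyst intermediate B (K2 = 2.9 L mol⁻¹, k2 = 1.1 L mol⁻¹ min⁻¹)
    catalyst intermediate B ⇌ by-product + catalyst intermediate C (K3 = 0.047 M, k3 = 0.15 min⁻¹)
    catalyst intermediate C → free catalyst + target (k4 = 1.3 min⁻¹)
    partner + free catalyst + target → free catalyst + over-reaction product (k5 = 0.26 L² mol⁻² min⁻¹)

| setting | Monday's | Thursday's | Wednesday's | Sunday's |
|---|---|---|---|---|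
| substrate | 0.069 M | 0.069 M | 0.069 M | 0.069 M |
| partner | 1.00 equiv | 2.00 equiv | 4.00 equiv | 8.00 equiv |
| free catalyst | 2 mol% | 2 mol% | 2 mol% | 2 mol% |
| time | 5.0 d | 5.0 d | 5.0 d | 5.0 d |

- amount of target at the end, in percent of the substrate charged for Monday's, Thursday's, Wednesday's, Sunday's, in this order
- how that number moves from the first to the last of them (rises all the way / hardly changes / falls, then rises / falls all the way / rises, then falls)

- "hardly changes" means that all values lie within two and a half points (for a concentration: within two and a half percent of the largest)
- run time (Monday's): 5.0 d

Take over Monday's flask by reckoning the pace of one catalyst as charged. Free catalyst captures substrate at 0.0690 min⁻¹, and intermediate A then falls back at 0.101 min⁻¹ or goes on with partner. Of the intermediate B so formed, a share of 0.283 goes forward, so intermediate A goes on at a net 0.0215 min⁻¹, slower than it falls back. Set aside the catalyst held as intermediate B, and one catalyst makes 11.2 d⁻¹. Divide the turns owed by that pace to get the clearing time, the days needed to turn the charge over at the starting pace: 4.48 d.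

Do not expect Monday's flask to hold that pace: its substrate and partner start from equal charges, and the cycle consumes both. Treat the pace as following both fractions, and 47.3% of the substrate remains at 5.0 d, which puts about 52.7% through the cycle, counting target and whatever over-reaction takes from it. Do not fear over-reaction in Monday's flask, where the half-life of target by that step, with the other concentrations as charged, is 19 d, longer than the run. Do watch the target in Sunday's flask, though: scaled to its partner charge, that half-life is 2.43 d, shorter than the run.

My reckoning of the substrate stops at Monday's flask, so it gives no row. The forecast covers the row with 53%, 72%, 70% and 45%, so rises, then falls, and it says of the larger charges that “the substrate is used up early, and the target then sits exposed to over-reaction”.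

The flasks give 52.5%, 72.0%, 68.3% and 41.8%, so rises, then falls, with the turn read at 2.6 equiv of partner. Monday's flask ends with 44.6% of its substrate unbound, against the 47.3% reckoned. Now put the clearing time to Sunday's flask, where partner stands at 85.3% of its charge at 2.50 d, so treat substrate as falling pseudo-first-order. The pace at that charge is 50.0 d⁻¹, the clearing time is 1.00 d, and the reckoned substrate at 2.50 d is 8.21%, where Sunday's flask held 9.18%.

(The constants belong to no real substance; what happens was integrated by code.)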